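**Plan**

- Locants used throughout: C1 = acetoxy carbon, C2 = ring CH2, C3 = ring CHBr, C4 = CMe2, C5 = ring =CH, C6 = ring alkene carbon carrying the side chain, C7 = side-chain CHBr, C8 = CH2Cl.
- Retrosynthesis: both C–Br bonds are cut to carbinols of opposite configuration, C7–C8 to a C7 ester, the C5 vinyl hydrogen to a C5 ketone, and the C1 oxygen to silicon. The cyclohexene ring is then cut at C1–C6 and C3–C4.
- Enabling feature: with C5 as ketone and C7 as ester, C4–C5–C6–C7 is a 1,3-dicarbonyl unit in which C6 is the acidic carbon and C4 the γ-carbon. The quaternary C4 forbids dehydration of an aldol at C3, and C1–C2–C3 becomes a β-silyl enal, electrophilic at C1 and C3.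
- Forward: the ring C1–C6 forms in one operation by Michael addition (C6 to C1) and aldol closure (C4 to C3). The C5 oxygen then leaves via the enol triflate, C3–OH becomes C3–Br, the ester becomes the chloromethyl ketone, silicon becomes oxygen, and the C7 carbinol becomes the second bromide.
- Stereochemistry: C1 is set by the amine catalyst in the key step. C3 is relayed from C1 in the same step (reversible aldol) and later inverted by bromide. C7 is set by an oxazaborolidine-catalysed reduction and inverted by bromide.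

Key step: step 3

Remark: the target is read as (1R,5S)-5-bromo-2-[(1S)-1-bromo-2-chloroethyl]-4,4-dimethylcyclohex-2-en-1-yl acetate, with acetate and ring bromine cis.

**Step 1**
Reactants: 1 prop-2-yn-1-ol; 2 dimethyl(phenyl)silane
Product: 3 (2E)-3-[dimethyl(phenyl)silyl]prop-2-en-1-ol
Conditions: Pt2(dvds)3 (0.1 mol %; dvds = 1,3-divinyl-1,1,3,3-tetramethyldisiloxane), P(t-Bu)3, THF, rt
Reagents that add atoms: none
Why: Platinum-catalysed cis-hydrosilylation of the terminal alkyne; the bulky phosphine should direct silicon to the terminal carbon and give the (E)-vinylsilane.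

**Step 2**
Reactants: 3 (2E)-3-[dimethyl(phenyl)silyl]prop-2-en-1-ol
Product: 4 (2E)-3-[dimethyl(phenyl)silyl]prop-2-enal
Conditions: 2,2,6,6-tetramethylpiperidin-1-oxyl (10 mol %), PhI(OAc)2, CH2Cl2, rt
Reagents that add atoms: none
Why: Nitroxyl-catalysed oxidation of the allylic alcohol stops at the aldehyde and should leave the vinylsilane and its (E) geometry untouched.

**Step 3**
Reactants: 4 (2E)-3-[dimethyl(phenyl)silyl]prop-2-enal; 5 methyl 4-methyl-3-oxopentanoate
Product: 7 methyl (4R,6R)-6-[dimethyl(phenyl)silyl]-2,4-dihydroxy-3,3-dimethylcyclohex-1-ene-1-carboxylate (enol tautomer of the cyclic keto ester), via keto aldehyde 6 (not isolated)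
Conditions: (S)-2-[diphenyl(trimethylsilyloxy)methyl]pyrrolidine (10 mol %), PhCO2H (10 mol %), PhMe, 0 °C to rt; then TsOH·H2O (20 mol %), wet PhMe, 40 °C
Reagents that add atoms: none
Why: The amine condenses with 4 to an (E)-iminium ion, the enol of 5 adds through its acidic carbon C6 to the β-carbon C1, and hydrolysis frees keto aldehyde 6 and the catalyst; added acid then enolises the C5 ketone toward C4 and this enol adds to the aldehyde carbon C3. The closest known reaction type is the amine-catalysed Michael/aldol [3+3] annulation of β-keto esters with enals used to make cyclohexenones, which here stops at the aldol because C4 is quaternary. The carbocycle closes in a 6-(enolendo)-exo-trig aldol. C1 is set by the catalyst, C6 attacking the iminium face opposite the diphenyl(silyloxy)methyl group to give the (R) silyl-bearing carbon. C3 is set by substrate control under the reversible acid conditions: in the enolised keto ester the silyl group on C1 should sit pseudoaxial to avoid A(1,2) strain with the ester, so the carbinol should settle equatorial and trans to silicon (4R). The step needs carbon–carbon closure at C4 instead of oxygen closure to the lactol or attack by C6: the lactol reopens in wet acid, C6 could only form a four-membered ring, and the product cannot dehydrate.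

**Step 4**
Reactants: 7 methyl (4R,6R)-6-[dimethyl(phenyl)silyl]-2,4-dihydroxy-3,3-dimethylcyclohex-1-ene-1-carboxylate
Product: 8 methyl (4R,6R)-6-[dimethyl(phenyl)silyl]-4-hydroxy-3,3-dimethyl-2-(trifluoromethanesulfonyloxy)cyclohex-1-ene-1-carboxylate
Conditions: NaH (1.05 equiv), THF, 0 °C; then PhNTf2, 0 °C to rt; aqueous work-up
Reagents that add atoms: N-phenylbis(trifluoromethanesulfonimide), O=S(=O)(N(c1ccccc1)S(=O)(=O)C(F)(F)F)C(F)(F)F
Why: One equivalent of NaH deprotonates only the 1,3-dicarbonyl unit, and the enolate oxygen on C5 is sulfonylated (enol triflate formation) by a reagent that should not touch the neutral, hindered C3 carbinol.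

**Step 5**
Reactants: 8 methyl (4R,6R)-6-[dimethyl(phenyl)silyl]-4-hydroxy-3,3-dimethyl-2-(trifluoromethanesulfonyloxy)cyclohex-1-ene-1-carboxylate
Product: 9 methyl (4R,6R)-6-[dimethyl(phenyl)silyl]-4-hydroxy-3,3-dimethylcyclohex-1-ene-1-carboxylate
Conditions: Pd(OAc)2 (5 mol %), PPh3 (10 mol %), HCO2H, Et3N, DMF, 60 °C
Reagents that add atoms: none
Why: Palladium-catalysed formate reduction of a vinyl triflate (oxidative addition to zerovalent palladium, formate exchange, loss of CO2, reductive elimination) should put hydrogen on C5 and fix the C5=C6 alkene.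

**Step 6**
Reactants: 9 methyl (4R,6R)-6-[dimethyl(phenyl)silyl]-4-hydroxy-3,3-dimethylcyclohex-1-ene-1-carboxylate
Product: 10 methyl (4S,6R)-4-bromo-6-[dimethyl(phenyl)silyl]-3,3-dimethylcyclohex-1-ene-1-carboxylate
Conditions: CBr4, PPh3, PhMe, 60 °C
Reagents that add atoms: tetrabromomethane, BrC(Br)(Br)Br
Why: Appel reaction: bromide displaces the oxyphosphonium group on C3 in an SN2 step with inversion (4R to 4S), placing bromine cis to the C1 substituent; silyl group, ester and alkene should be inert to these neutral conditions.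

**Step 7**
Reactants: 10 methyl (4S,6R)-4-bromo-6-[dimethyl(phenyl)silyl]-3,3-dimethylcyclohex-1-ene-1-carboxylate
Product: 11 1-{(4S,6R)-4-bromo-6-[dimethyl(phenyl)silyl]-3,3-dimethylcyclohex-1-en-1-yl}-2-chloroethan-1-one
Conditions: ICH2Cl, MeLi·LiBr, THF/Et2O, −78 °C; cold aqueous quench
Reagents that add atoms: chloroiodomethane, ClCI
Why: Acyl substitution by chloromethyllithium generated in the presence of the ester (carbenoid homologation of an ester to an α-chloro ketone); the tetrahedral lithium alkoxide should persist at −78 °C so the ketone is released only on quench, and the hindered secondary bromide and the C–Si bond should not react.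

**Step 8**
Reactants: 11 1-{(4S,6R)-4-bromo-6-[dimethyl(phenyl)silyl]-3,3-dimethylcyclohex-1-en-1-yl}-2-chloroethan-1-one
Product: 13 1-[(4S,6R)-4-bromo-6-hydroxy-3,3-dimethylcyclohex-1-en-1-yl]-2-chloroethan-1-one, via acetoxysilane 12 (not isolated)
Conditions: Hg(OAc)2, AcOOH (32% in AcOH), AcOH, rt; aqueous work-up
Reagents that add atoms: peracetic acid, CC(=O)OO
Why: Fleming–Tamao oxidation: Hg(OAc)2 cleaves the Si–phenyl bond, the peracid attacks silicon and C1 migrates from silicon to oxygen with retention; the allylsilane alkene is part of an enone, so electrophilic desilylation with allylic shift should not compete.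

**Step 9**
Reactants: 13 1-[(4S,6R)-4-bromo-6-hydroxy-3,3-dimethylcyclohex-1-en-1-yl]-2-chloroethan-1-one
Product: 14 (1R,5S)-5-bromo-2-(chloroacetyl)-4,4-dimethylcyclohex-2-en-1-yl acetate
Conditions: Ac2O, Sc(OTf)3 (1 mol %), MeCN, 0 °C
Reagents that add atoms: acetic anhydride, CC(=O)OC(C)=O
Why: Lewis-acid-catalysed acetylation of the only free hydroxyl; no nucleophilic amine is present that could alkylate on the chloromethyl ketone.

**Step 10**
Reactants: 14 (1R,5S)-5-bromo-2-(chloroacetyl)-4,4-dimethylcyclohex-2-en-1-yl acetate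
Product: 15 (1R,5S)-5-bromo-2-[(1R)-2-chloro-1-hydroxyethyl]-4,4-dimethylcyclohex-2-en-1-yl acetate
Conditions: (R)-1-methyl-3,3-diphenyltetrahydro-1H,3H-pyrrolo[1,2-c][1,3,2]oxazaborole (20 mol %), catecholborane, PhMe, −78 °C; MeOH, then pH 7 buffer
Reagents that add atoms: none
Why: Corey–Bakshi–Shibata reduction: the ketone should bind the oxazaborolidine with the ring alkenyl group as the large and chloromethyl as the small substituent, so hydride is delivered 1,2 to give the (R) carbinol at C7 under catalyst control.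

**Step 11**
Reactants: 15 (1R,5S)-5-bromo-2-[(1R)-2-chloro-1-hydroxyethyl]-4,4-dimethylcyclohex-2-en-1-yl acetate
Product: 16 (1R,5S)-5-bromo-2-[(1S)-1-bromo-2-chloroethyl]-4,4-dimethylcyclohex-2-en-1-yl acetate
Conditions: CBr4, PPh3, CH2Cl2, 0 °C
Reagents that add atoms: tetrabromomethane, BrC(Br)(Br)Br
Why: Appel reaction at the allylic carbinol: SN2 displacement with inversion should give the (S) bromide; the β-chlorine disfavours ionisation and the neopentyl position C5 disfavours substitution with allylic shift.

**Compound list**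

1 | prop-2-yn-1-ol | C#CCO | starting material
2 | dimethyl(phenyl)silane | C[SiH](C)c1ccccc1 | starting material
3 | (2E)-3-[dimethyl(phenyl)silyl]prop-2-en-1-ol | OC/C=C/[Si](C)(C)c1ccccc1 | intermediate
4 | (2E)-3-[dimethyl(phenyl)silyl]prop-2-enal | O=C/C=C/[Si](C)(C)c1ccccc1 | intermediate
5 | methyl 4-methyl-3-oxopentanoate | COC(=O)CC(=O)C(C)C | starting material
6 | methyl 2-{(1R)-1-[dimethyl(phenyl)silyl]-3-oxopropyl}-4-methyl-3-oxopentanoate (both C2 epimers, equilibrating) | C[Si](C)(c1ccccc1)[C@H](CC=O)C(C(=O)OC)C(=O)C(C)C | intermediate (not isolated)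
7 | methyl (4R,6R)-6-[dimethyl(phenyl)silyl]-2,4-dihydroxy-3,3-dimethylcyclohex-1-ene-1-carboxylate (enol tautomer) | C[Si](C)(c1ccccc1)[C@@H]2C[C@@H](O)C(C)(C)C(O)=C2C(=O)OC | intermediate
8 | methyl (4R,6R)-6-[dimethyl(phenyl)silyl]-4-hydroxy-3,3-dimethyl-2-(trifluoromethanesulfonyloxy)cyclohex-1-ene-1-carboxylate | C[Si](C)(c1ccccc1)[C@@H]2C[C@@H](O)C(C)(C)C(OS(=O)(=O)C(F)(F)F)=C2C(=O)OC | intermediate
9 | methyl (4R,6R)-6-[dimethyl(phenyl)silyl]-4-hydroxy-3,3-dimethylcyclohex-1-ene-1-carboxylate | C[Si](C)(c1ccccc1)[C@@H]2C[C@@H](O)C(C)(C)C=C2C(=O)OC | intermediate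
10 | methyl (4S,6R)-4-bromo-6-[dimethyl(phenyl)silyl]-3,3-dimethylcyclohex-1-ene-1-carboxylate | C[Si](C)(c1ccccc1)[C@@H]2C[C@H](Br)C(C)(C)C=C2C(=O)OC | intermediate
11 | 1-{(4S,6R)-4-bromo-6-[dimethyl(phenyl)silyl]-3,3-dimethylcyclohex-1-en-1-yl}-2-chloroethan-1-one | C[Si](C)(c1ccccc1)[C@@H]2C[C@H](Br)C(C)(C)C=C2C(=O)CCl | intermediate
12 | [(1R,5S)-5-bromo-2-(chloroacetyl)-4,4-dimethylcyclohex-2-en-1-yl]dimethylsilyl acetate | CC(=O)O[Si](C)(C)[C@@H]1C[C@H](Br)C(C)(C)C=C1C(=O)CCl | intermediate (not isolated)
13 | 1-[(4S,6R)-4-bromo-6-hydroxy-3,3-dimethylcyclohex-1-en-1-yl]-2-chloroethan-1-one | O[C@@H]1C[C@H](Br)C(C)(C)C=C1C(=O)CCl | intermediate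
14 | (1R,5S)-5-bromo-2-(chloroacetyl)-4,4-dimethylcyclohex-2-en-1-yl acetate | CC(=O)O[C@@H]1C[C@H](Br)C(C)(C)C=C1C(=O)CCl | intermediate
15 | (1R,5S)-5-bromo-2-[(1R)-2-chloro-1-hydroxyethyl]-4,4-dimethylcyclohex-2-en-1-yl acetate | CC(=O)O[C@@H]1C[C@H](Br)C(C)(C)C=C1[C@@H](O)CCl | intermediate
16 | (1R,5S)-5-bromo-2-[(1S)-1-bromo-2-chloroethyl]-4,4-dimethylcyclohex-2-en-1-yl acetate | CC(=O)O[C@@H]1C[C@H](Br)C(C)(C)C=C1[C@H](Br)CCl | target

**Summary**

Total steps: 11. Longest linear sequence: 11 steps (1 to 16; keto ester 5 enters at step 3).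

**Steps most likely to fail**

Step 3. Closure of the hindered tertiary γ-enol onto the aldehyde may be slower than diversion of keto aldehyde 6 into its lactol and, by loss of water, into a 4H-pyran. The aldol equilibrium may also fail to favour the trans carbinol clearly.
Fallback, setting out from 4 and 5 and returning at 7: the two bonds are made in separate steps and in the reverse order.
- The dianion of 5 (NaH, then n-BuLi, THF, 0 °C) should add through its γ-carbon to the aldehyde of 4 at −78 °C to give the racemic δ-hydroxy β-keto ester F1 (C3–C4 bond).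
- Dess–Martin periodinane should oxidise it to the β-silyl enone F2.
- A 6-endo intramolecular Michael addition of C6 to C1 under iminium activation should close the C1–C6 bond and set C1, giving the cyclic diketo ester F3. The catalyst is 9-amino-9-deoxy-epi-quinine with CF3CO2H, or its quinidine-derived pseudo-enantiomer, whichever delivers the (R) centre.
- Reduction of the isolated C3 ketone (NaBH4, CeCl3·7H2O, MeOH, −78 °C), then equilibration of the carbinol through retro-aldol/aldol with TsOH·H2O in wet toluene, should lead to 7.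

Step 6. E2 loss of the oxyphosphonium group toward C2, or a 1,2-methyl shift from C4, may outrun backside attack at the neopentyl carbinol. Substitution must also pass through the minor half-chair in which the C–O bond is axial and the bulky silyl group equatorial.
Fallback, setting out from 9 and returning at 16: bromination is postponed to the end, when C1 carries the small acetate, and both bromides are made together.
- Excess chloromethyllithium (ICH2Cl, MeLi·LiBr, −78 °C) should convert 9 into the hydroxy chloromethyl ketone F4.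
- Hg(OAc)2/AcOOH should oxidise the C–Si bond to give the diol F5.
- AcCl with 2,4,6-collidine at −78 °C should acetylate only the allylic C1 hydroxyl, giving the hydroxy acetate F6.
- The oxazaborolidine reduction of step 10 should give the diol F7.
- CBr4/PPh3 should then replace both carbinols with inversion in one operation to give 16.

Step 7. α-Elimination of the carbenoid may outpace its addition to the hindered, conjugated ester, and a second addition to the released ketone would give a chlorohydrin.
Fallback, setting out from 10 and returning at 11: the carbenoid is added to an aldehyde instead of an ester.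
- (Me2CHCH2)2AlH in CH2Cl2 at −78 °C should reduce 10 to the allylic alcohol F8.
- MnO2 should oxidise it to the enal F9.
- ICH2Cl/MeLi·LiBr at −78 °C should add to the aldehyde to give the chlorohydrin F10 as both carbinol epimers.
- Dess–Martin periodinane should converge both epimers on 11.

**Further compounds**

F1 | step 3 | methyl (6E)-7-[dimethyl(phenyl)silyl]-5-hydroxy-4,4-dimethyl-3-oxohept-6-enoate (racemic) | COC(=O)CC(=O)C(C)(C)C(O)/C=C/[Si](C)(C)c1ccccc1
F2 | step 3 | methyl (6E)-7-[dimethyl(phenyl)silyl]-4,4-dimethyl-3,5-dioxohept-6-enoate | COC(=O)CC(=O)C(C)(C)C(=O)/C=C/[Si](C)(C)c1ccccc1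
F3 | step 3 | methyl (6R)-6-[dimethyl(phenyl)silyl]-2-hydroxy-3,3-dimethyl-4-oxocyclohex-1-ene-1-carboxylate | C[Si](C)(c1ccccc1)[C@@H]2CC(=O)C(C)(C)C(O)=C2C(=O)OC
F4 | step 6 | 2-chloro-1-{(4R,6R)-6-[dimethyl(phenyl)silyl]-4-hydroxy-3,3-dimethylcyclohex-1-en-1-yl}ethan-1-one | C[Si](C)(c1ccccc1)[C@@H]2C[C@@H](O)C(C)(C)C=C2C(=O)CCl
F5 | step 6 | 2-chloro-1-[(4R,6R)-4,6-dihydroxy-3,3-dimethylcyclohex-1-en-1-yl]ethan-1-one | O[C@@H]1C[C@@H](O)C(C)(C)C=C1C(=O)CCl
F6 | step 6 | (1R,5R)-2-(chloroacetyl)-5-hydroxy-4,4-dimethylcyclohex-2-en-1-yl acetate | CC(=O)O[C@@H]1C[C@@H](O)C(C)(C)C=C1C(=O)CCl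
F7 | step 6 | (1R,5R)-2-[(1R)-2-chloro-1-hydroxyethyl]-5-hydroxy-4,4-dimethylcyclohex-2-en-1-yl acetate | CC(=O)O[C@@H]1C[C@@H](O)C(C)(C)C=C1[C@@H](O)CCl
F8 | step 7 | {(4S,6R)-4-bromo-6-[dimethyl(phenyl)silyl]-3,3-dimethylcyclohex-1-en-1-yl}methanol | C[Si](C)(c1ccccc1)[C@@H]2C[C@H](Br)C(C)(C)C=C2CO
F9 | step 7 | (4S,6R)-4-bromo-6-[dimethyl(phenyl)silyl]-3,3-dimethylcyclohex-1-ene-1-carbaldehyde | C[Si](C)(c1ccccc1)[C@@H]2C[C@H](Br)C(C)(C)C=C2C=O
F10 | step 7 | 1-{(4S,6R)-4-bromo-6-[dimethyl(phenyl)silyl]-3,3-dimethylcyclohex-1-en-1-yl}-2-chloroethan-1-ol (both carbinol epimers) | C[Si](C)(c1ccccc1)[C@@H]2C[C@H](Br)C(C)(C)C=C2C(O)CCl
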